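The reagent in the second phase had to cross into the reaction phase before it could meet the starting material.

starting material 17 mM; reagent in the second phase 1.10 equiv; time 30 s; volume of the second phase over the first 0.50

    2 starting material → self-condensation product (k1 = 0.0041 L mol⁻¹ s⁻¹)
    reagent in the reaction phase ⇌ dormant form (K2 = 1.4, k2 = 0.0041 s⁻¹)
    reagent in the reaction phase ⇌ reagent in the second phase, rate k3*([reagent in the reaction phase] - [reagent in the second phase]/K3) per volume of the first phase (K3 = 0.58, k3 = 0.74 s⁻¹)
    target → decomposed product (k4 = 0.076 s⁻¹)
    target ⇌ product in the second phase, rate k5*([target] - [product in the second phase]/K5) per volume of the first phase (K5 = 0.40, k5 = 0.062 s⁻¹)
    starting material + reagent in the reaction phase → target (k6 = 5.4 L mol⁻¹ s⁻¹)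

- percentages count the starting material that a species holds: one self-condensation product counts as two
- target is meant together with its product in the second phase
- two of one species on the left: rate k times its square, two consumed each time
- in the second phase: reagent in the second phase, product in the second phase; everything else is in the first
- charges count per volume of the first phase; a concentration in a rate is the amount of a species over the volume of its own phase; every rate counts per litre of the first phase
- run time (flask): 30 s

- target and product in the second phase together at 30 s, in percent of the starting material charged
- the change that raises the amount of target and product in the second phase together at 30 s, in percent of the starting material charged most ("none" if none brings more than 2 percentage points) (south-east / south / north / none)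
- amount of target and product in the second phase together at 30 s, in percent of the starting material charged, after south

With the partition balanced and before any coupling, I reckoned 14.5 mM of reagent in the reaction phase. I carried one quantity, the race ratio ρ: 5.4 L mol⁻¹ s⁻¹ times [reagent in the reaction phase], which is a pseudo-first-order constant for the starting material, divided by the target's decay constant 0.076 s⁻¹. With that reckoned amount it stood at 1.03. The rule that goes with it is that, leaving aside traffic between the phases, target in the reaction phase rises while ρ[starting material] exceeds [target in the reaction phase]. The ratio began close to one, and it drifts down as [reagent in the reaction phase] falls. With ρ held at one, the two-step formula gave me 23.3% at 30 s, and I committed to roughly that.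

Then I took the settings in turn. The reagent's exchange between the phases relaxes with a half-time of 0.211 s, far shorter than the 7.6 s half-life of the reagent in coupling, so I expected nothing from doubling its coefficient. The target's exchange relaxes in 1.86 s, shorter than its 9.1 s decay half-life, so I expected little from doubling that one too. Doubling the reagent takes the reckoned ρ from 1.03 to 2.06, which makes target sooner but leaves it older at the reading. I expected a gain there, though I could not size it by hand.

The forecast gave 21.4% (19.5% to 23.5%), north as the best change, and 21.7% (19.7% to 23.8%) after south, holding that “the yield is set by the coupling rate racing decomposition of the target”.

The flask gave 22.0%. South-east, the doubled transfer coefficient of the reagent, changed this by −0.1 percentage points; south, the doubled transfer coefficient of the target, changed it by 0.057 points, reaching 22.1%; and north, the doubled amount of reagent, changed it by 3.1 points, so the best change was north.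

In this flask at 30.0 s, the 4.51 mM of reagent in the reaction phase put ρ at 0.320, and ρ[starting material] over [target in the reaction phase] was 0.520, on the falling side of the rule. The neighbour charged with 6.8 mM of starting material, at the same equivalents, starts at ρ of 0.412, lower than 1.03, so I reckoned slower coupling there. At 30.0 s that neighbour held 52.2% of its starting material, its same ratio was 0.749, and its target and product in the second phase together came to 17.4%.

The numbers of this flask are assumed; the rest is arithmetic.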